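**Retrosynthetic overview**
1. The target is daidzein carrying a (1Z,3R)-3,7-dimethylocta-1,6-dien-1-yl chain at C3' of ring B. All three rings (benzopyranone rings A/C and phenol ring B) are bought with daidzein, so no ring is formed in the route.
2. Key disconnection: the C3'(aryl)–C1(alkenyl) bond, giving 7-O-TIPS-daidzein (C3'–H, not functionalised) and (1Z,3R)-1-iodo-3,7-dimethylocta-1,6-diene, joined by a one-pot O-boryl-directed Ir C–H borylation/Suzuki–Miyaura coupling.
3. Enabling feature: the free 4'-OH of ring B with its two equivalent unsubstituted ortho carbons C3'/C5'. As its O–Bpin ester it steers iridium to C3'–H, while the more acidic 7-OH of ring A (para to C4a, conjugated with the C4 carbonyl) is capped selectively with TIPS, which also shields C6 and C8.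
4. The Z-alkenyl iodide comes from the 1-iodoalkyne by cis-reduction with diimide, the iodoalkyne from (3R)-3,7-dimethyloct-6-en-1-yne, and the alkyne from (R)-citronellal (aldehyde to alkyne through its alkenyl nonaflate). The stereocentre is bought with citronellal.
5. Last step: fluoride desilylation of the 7-O-TIPS ether.

Key step: step 5

Remark: the side-chain stereocentre of the target is (R); it is taken unchanged from commercial (R)-(+)-citronellal, which is assumed to be of high enantiomeric purity.

**Step 1**
Reactants: 1 daidzein (7-hydroxy-3-(4-hydroxyphenyl)-4H-chromen-4-one)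
Product: 2 3-(4-hydroxyphenyl)-7-[(triisopropylsilyl)oxy]-4H-chromen-4-one
Conditions: t-BuOK (1.0 equiv), DMF, 0 °C; then TIPSCl (1.05 equiv), 0 °C to rt
Reagents that add atoms: chlorotriisopropylsilane (TIPSCl) CC(C)[Si](Cl)(C(C)C)C(C)C
Why: The 7-OH is para to C4a and conjugated with the C4 carbonyl, which makes it by far the more acidic phenol, so one equivalent of base should give the 7-phenoxide, which is O-silylated while the 4'-OH stays free (regioselective silyl ether formation from the more acidic phenoxide).

**Step 2**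
Reactants: 3 (R)-citronellal ((3R)-3,7-dimethyloct-6-enal)
Product: 5 (3R)-3,7-dimethyloct-6-en-1-yne, via alkenyl nonaflate 4 (not isolated)
Conditions: NfF (1.2 equiv), P2-Et phosphazene base (2.3 equiv), DMF, −30 °C to rt
Reagents that add atoms: none
Why: The phosphazene base enolises the aldehyde, NfF traps the enolate as alkenyl nonaflate 4, and a second equivalent of base eliminates nonaflate to the terminal alkyne (one-pot aldehyde-to-alkyne conversion by enol sulfonylation–elimination); the C3 stereocentre is β to the carbonyl and is not deprotonated, and the product rests as its acetylide, which should guard against propargyl–allenyl isomerisation.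

**Step 3**
Reactants: 5 (3R)-3,7-dimethyloct-6-en-1-yne
Product: 6 (3R)-1-iodo-3,7-dimethyloct-6-en-1-yne
Conditions: NIS (1.1 equiv), AgNO3 (10 mol%), acetone, rt, dark
Reagents that add atoms: N-iodosuccinimide (NIS) O=C1CCC(=O)N1I
Why: Silver(I) forms the acetylide of the terminal alkyne, which is iodinated by NIS (silver-catalysed electrophilic iodination of a terminal alkyne); the trisubstituted alkene and the propargylic stereocentre should be untouched under these neutral conditions.

**Step 4**
Reactants: 6 (3R)-1-iodo-3,7-dimethyloct-6-en-1-yne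
Product: 7 (1Z,3R)-1-iodo-3,7-dimethylocta-1,6-diene
Conditions: 2-nitrobenzenesulfonyl hydrazide (NBSH, 2.5 equiv), Et3N, THF/i-PrOH, rt
Reagents that add atoms: none
Why: Diimide generated in situ from NBSH and Et3N transfers two hydrogens to the iodoalkyne through a concerted six-membered syn transition state, which should give the cis (1Z) iodoalkene (diimide reduction of a 1-iodoalkyne); the hindered trisubstituted alkene reacts much more slowly and the stereocentre is not involved.

**Step 5**
Reactants: 2 3-(4-hydroxyphenyl)-7-[(triisopropylsilyl)oxy]-4H-chromen-4-one + 7 (1Z,3R)-1-iodo-3,7-dimethylocta-1,6-diene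
Product: 10 3-{3-[(1Z,3R)-3,7-dimethylocta-1,6-dien-1-yl]-4-hydroxyphenyl}-7-[(triisopropylsilyl)oxy]-4H-chromen-4-one, via aryl O-boronate 8 (not isolated), via ortho C-boronate 9 (not isolated)
Conditions: HBpin (1.1 equiv), THF, rt; [Ir(OMe)(cod)]2 (2 mol%), dtbpy (4 mol%), B2pin2 (1.0 equiv), 70 °C; volatiles removed; then 7 (1.2 equiv), Pd(PPh3)4 (5 mol%), 2 M aq K3PO4, THF, 50 °C
Reagents that add atoms: none
Why: HBpin converts the free 4'-OH into the O–Bpin ester 8, whose oxygen is held against the electron-poor bipyridine of the Ir(III) tris(boryl) catalyst, so that C–H oxidative addition and C–B reductive elimination occur at the adjacent C3'–H to give 9; aqueous phosphate then hydrolyses the O–B bond, Pd(0) inserts into the C–I bond of 7, the ate complex of the C3' boronate transmetallates and reductive elimination forms the C3'–C1 bond (closest known reaction types: traceless O-boryl-directed ortho C–H borylation of phenols and one-pot C–H borylation/Suzuki–Miyaura coupling). No ring is closed and no stereocentre is created; the C3 stereocentre of 7 is a spectator because neither the alkenyl–palladium species nor the base touches the allylic C–H. The step needs site selectivity and retention of the Z geometry: C3' and C5' are equivalent by rotation about the C3–C1' bond and are the only C–H bonds ortho to the directing O–Bpin, C8 lies between the pyran oxygen and the bulky OTIPS group, C6 is ortho to OTIPS, C5 and C2'/C6' carry an ortho substituent without any directing contact, and C2–H of the pyranone lies beside the twisted 3-aryl group. The Z geometry should be carried over because oxidative addition, transmetallation and reductive elimination at an sp2 carbon all proceed with retention, and the diene partner is added only after the boron hydride has been removed, so its two C=C bonds never meet the Ir–boryl catalyst.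

**Step 6**
Reactants: 10 3-{3-[(1Z,3R)-3,7-dimethylocta-1,6-dien-1-yl]-4-hydroxyphenyl}-7-[(triisopropylsilyl)oxy]-4H-chromen-4-one
Product: 11 3-{3-[(1Z,3R)-3,7-dimethylocta-1,6-dien-1-yl]-4-hydroxyphenyl}-7-hydroxy-4H-chromen-4-one
Conditions: TBAF (1.2 equiv), AcOH (1.2 equiv), THF, 0 °C
Reagents that add atoms: none
Why: Fluoride attacks silicon of the aryl silyl ether and releases the acidic 7-phenol, with AcOH as buffer so that neither the pyranone nor the Z-alkene sees strong base (fluoride-mediated desilylation).

**Compound list**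
1 | daidzein, 7-hydroxy-3-(4-hydroxyphenyl)-4H-chromen-4-one | Oc1ccc(-c2coc3cc(O)ccc3c2=O)cc1 | starting material
2 | 3-(4-hydroxyphenyl)-7-[(triisopropylsilyl)oxy]-4H-chromen-4-one | Oc1ccc(-c2coc3cc(O[Si](C(C)C)(C(C)C)C(C)C)ccc3c2=O)cc1 | intermediate
3 | (R)-citronellal, (3R)-3,7-dimethyloct-6-enal | CC(C)=CCC[C@@H](C)CC=O | starting material
4 | (3R)-3,7-dimethylocta-1,6-dien-1-yl nonafluorobutane-1-sulfonate (E/Z mixture, formed in situ) | CC(C)=CCC[C@@H](C)C=COS(=O)(=O)C(F)(F)C(F)(F)C(F)(F)C(F)(F)F | intermediate
5 | (3R)-3,7-dimethyloct-6-en-1-yne | CC(C)=CCC[C@@H](C)C#C | intermediate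
6 | (3R)-1-iodo-3,7-dimethyloct-6-en-1-yne | CC(C)=CCC[C@@H](C)C#CI | intermediate
7 | (1Z,3R)-1-iodo-3,7-dimethylocta-1,6-diene | CC(C)=CCC[C@@H](C)/C=C\I | intermediate
8 | 3-{4-[(4,4,5,5-tetramethyl-1,3,2-dioxaborolan-2-yl)oxy]phenyl}-7-[(triisopropylsilyl)oxy]-4H-chromen-4-one (formed in situ) | CC1(C)OB(Oc2ccc(-c3coc4cc(O[Si](C(C)C)(C(C)C)C(C)C)ccc4c3=O)cc2)OC1(C)C | intermediate
9 | 3-{3-(4,4,5,5-tetramethyl-1,3,2-dioxaborolan-2-yl)-4-[(4,4,5,5-tetramethyl-1,3,2-dioxaborolan-2-yl)oxy]phenyl}-7-[(triisopropylsilyl)oxy]-4H-chromen-4-one (formed in situ) | CC1(C)OB(Oc2ccc(-c3coc4cc(O[Si](C(C)C)(C(C)C)C(C)C)ccc4c3=O)cc2B2OC(C)(C)C(C)(C)O2)OC1(C)C | intermediate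
10 | 3-{3-[(1Z,3R)-3,7-dimethylocta-1,6-dien-1-yl]-4-hydroxyphenyl}-7-[(triisopropylsilyl)oxy]-4H-chromen-4-one | CC(C)=CCC[C@@H](C)/C=C\c1cc(-c2coc3cc(O[Si](C(C)C)(C(C)C)C(C)C)ccc3c2=O)ccc1O | intermediate
11 | 3-{3-[(1Z,3R)-3,7-dimethylocta-1,6-dien-1-yl]-4-hydroxyphenyl}-7-hydroxy-4H-chromen-4-one | CC(C)=CCC[C@@H](C)/C=C\c1cc(-c2coc3cc(O)ccc3c2=O)ccc1O | target

**Step count and risks**
Total step count: 6. Longest linear sequence: 5 steps (3 to 5 to 6 to 7 to 10 to 11; steps 2, 3, 4, 5 and 6).

Steps most likely to fail:

Step 5. The iridium catalyst may borylate a C–H bond other than C3'–H (C2–H of the pyranone, or C5' as a second site), the ortho-hydroxy arylboronate may protodeboronate before it couples, or the Z-alkenyl–palladium species may isomerise. The fallback sets out from 2 and uses alkyne 5 in place of iodide 7. Compound 2 is iodinated ortho to the free phenol (NIS, cat. TsOH, MeCN, 0 °C) to give 3-(4-hydroxy-3-iodophenyl)-7-[(triisopropylsilyl)oxy]-4H-chromen-4-one F1. The phenol is acetylated (Ac2O, pyridine) to the aryl acetate F2, so that the later ortho-alkynylphenol cannot close to a benzofuran. Sonogashira coupling of F2 with 5 (PdCl2(PPh3)2, CuI, Et3N, THF, rt) should give the aryl alkyne F3. Semi-hydrogenation over Lindlar catalyst (H2, quinoline, EtOAc) should give the Z-alkene acetate F4. Methanolysis of the acetate (K2CO3, MeOH, 0 °C) comes back to the route at 10; should the silyl ether be lost as well, this only anticipates step 6.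

Step 2. The alkenyl nonaflate may eliminate incompletely, the aldehyde may self-condense before it is sulfonylated, or base-induced propargyl–allenyl isomerisation may erode the enantiomeric purity. The fallback sets out from 3 and degrades it by one carbon before putting that carbon back. Condensation with piperidine (K2CO3, 0 °C to rt) gives 1-[(1E,3R)-3,7-dimethylocta-1,6-dien-1-yl]piperidine F5. Copper-catalysed oxygenation of the enamine C=C bond (CuCl, O2, MeCN, rt) gives (2R)-2,6-dimethylhept-5-enal F6. Seyferth–Gilbert homologation with the Ohira–Bestmann reagent (K2CO3, MeOH, 0 °C to rt) comes back to the route at 5.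

Step 4. Diimide may over-reduce the product to the saturated iodide, stop short of full conversion, or cause reductive loss of iodine, leaving a Z-iodide that is hard to purify. The fallback sets out from 6. Hydroboration with dicyclohexylborane (THF, 0 °C) adds syn and places boron on the iodine-bearing carbon to give dicyclohexyl[(1Z,3R)-1-iodo-3,7-dimethylocta-1,6-dien-1-yl]borane F7. Protonolysis of the C–B bond with AcOH, with retention, comes back to the route at 7.

**Further compounds**
F1 | step 5 | 3-(4-hydroxy-3-iodophenyl)-7-[(triisopropylsilyl)oxy]-4H-chromen-4-one | Oc1ccc(-c2coc3cc(O[Si](C(C)C)(C(C)C)C(C)C)ccc3c2=O)cc1I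
F2 | step 5 | 2-iodo-4-{4-oxo-7-[(triisopropylsilyl)oxy]-4H-chromen-3-yl}phenyl acetate | CC(=O)Oc1ccc(-c2coc3cc(O[Si](C(C)C)(C(C)C)C(C)C)ccc3c2=O)cc1I
F3 | step 5 | 2-[(3R)-3,7-dimethyloct-6-en-1-yn-1-yl]-4-{4-oxo-7-[(triisopropylsilyl)oxy]-4H-chromen-3-yl}phenyl acetate | CC(C)=CCC[C@@H](C)C#Cc1cc(-c2coc3cc(O[Si](C(C)C)(C(C)C)C(C)C)ccc3c2=O)ccc1OC(C)=O
F4 | step 5 | 2-[(1Z,3R)-3,7-dimethylocta-1,6-dien-1-yl]-4-{4-oxo-7-[(triisopropylsilyl)oxy]-4H-chromen-3-yl}phenyl acetate | CC(C)=CCC[C@@H](C)/C=C\c1cc(-c2coc3cc(O[Si](C(C)C)(C(C)C)C(C)C)ccc3c2=O)ccc1OC(C)=O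
F5 | step 2 | 1-[(1E,3R)-3,7-dimethylocta-1,6-dien-1-yl]piperidine | CC(C)=CCC[C@@H](C)/C=C/N1CCCCC1
F6 | step 2 | (2R)-2,6-dimethylhept-5-enal | CC(C)=CCC[C@@H](C)C=O
F7 | step 4 | dicyclohexyl[(1Z,3R)-1-iodo-3,7-dimethylocta-1,6-dien-1-yl]borane | CC(C)=CCC[C@@H](C)/C=C(\I)B(C1CCCCC1)C1CCCCC1
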